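The carbocycle is read as a cyclopentadiene (ring A, C13=C12–C1=C2 with C14H2; locants below) whose termini C13 and C2 are spanned by a three-carbon vinylcarbene unit (C3–C4–C5). A rhodium vinylcarbenoid, tied through the future ring-C lactone to C9 of a ring-D-fused dienyl triflate, cyclopropanates C12=C13; the cis-divinylcyclopropane then undergoes Cope rearrangement. This single operation forms C5–C13 and C2–C3, closes rings B and C and sets C13 and C2 from the lone C9 stereocentre. C1 and C12 follow by deconjugative methylation and radical hydrogenation; the lactone is finally unmasked as a 1,5-dialdehyde that closes to the enol-ether acyl acetal.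

Key step: step 9

Remark (locants used throughout): C1 = C(CH3)(CO2Me); C2 = the CH next to it that also carries C3 and C14; C3=C4 = ring alkene; C5 = ring carbon of the enol ether; C6 = O–CH=; O7 = ring oxygen; C8 = acetal CH; C9 = CH bonded to C8; C10, C11 = the two CH2 groups; C12 = CH bonded to C1 and C11; C13 = quaternary carbon bonded to C5, C9, C12 and C14; C14 = CH2 between C2 and C13. Ring A = C1/C2/C14/C13/C12, ring B = C2/C3/C4/C5/C13/C14, ring C = C5/C6/O7/C8/C9/C13, ring D = C9/C10/C11/C12/C13. In this numbering the target is (1R,2S,8S,9R,12R,13S).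

Remark (assumption): 3-(hydroxymethyl)cyclopent-2-en-1-one (1) is taken as a purchasable compound.

Step 1
Reactants: 1 3-(hydroxymethyl)cyclopent-2-en-1-one
Product: 2 3-{[tri(propan-2-yl)silyl]oxymethyl}cyclopent-2-en-1-one
Conditions: TIPSCl, imidazole, CH2Cl2, 0 → 20 °C
Reagents that add atoms: chlorotri(propan-2-yl)silane, CC(C)[Si](Cl)(C(C)C)C(C)C
Why: Standard silylation of a primary alcohol gives an ether that should survive hydride, organolithium, palladium and Lewis acid in steps 2–4.

Step 2
Reactants: 2 3-{[tri(propan-2-yl)silyl]oxymethyl}cyclopent-2-en-1-one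
Product: 5 (3R)-3-{[tri(propan-2-yl)silyl]oxymethyl}cyclopent-1-en-1-yl trifluoromethanesulfonate, via silyl enol ether 3 (not isolated), via lithium enolate 4 (not isolated)
Conditions: CuCl, NaOt-Bu, p-Tol-BINAP (cat.; the antipode that gives the R centre), Ph2SiH2, toluene, −40 °C; then MeLi, THF, −78 °C; then PhNTf2, −78 → 0 °C
Reagents that add atoms: N-phenylbis(trifluoromethanesulfonimide), O=S(=O)(N(c1ccccc1)S(=O)(=O)C(F)(F)F)C(F)(F)F
Why: Asymmetric copper hydride conjugate reduction delivers hydride to the β-carbon (future C9) under control of the chiral bisphosphine, and the regiodefined silyl enol ether is transmetalated and trapped as the enol triflate, which fixes the C12=C13 double bond.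

Step 3
Reactants: 5 (3R)-enol triflate; 6 tributyl(ethenyl)stannane
Product: 7 1-[(3R)-3-{[tri(propan-2-yl)silyl]oxymethyl}cyclopent-1-en-1-yl]prop-2-en-1-one
Conditions: Pd(PPh3)4 (cat.), LiCl, CO (1 atm), THF, 55 °C
Reagents that add atoms: carbon monoxide, [C-]#[O+]
Why: Carbonylative Stille coupling of a vinyl triflate with a vinylstannane is the classical entry to cross-conjugated divinyl ketones and does not touch C9.

Step 4
Reactants: 7 divinyl ketone
Product: 8 (4R)-4-{[tri(propan-2-yl)silyl]oxymethyl}-3,4,5,6-tetrahydropentalen-1(2H)-one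
Conditions: FeCl3, CH2Cl2, −20 → 0 °C
Reagents that add atoms: none
Why: Nazarov cyclisation (4π-conrotatory closure of the pentadienyl cation) forms C13–C14, and proton loss from C13 should give the tetrasubstituted conjugated enone of ring A fused to ring D, with the C9 centre as a spectator.

Step 5
Reactants: 8 bicyclic enone silyl ether
Product: 9 (4R)-4-(hydroxymethyl)-3,4,5,6-tetrahydropentalen-1(2H)-one
Conditions: HF·pyridine, THF, 0 → 20 °C
Reagents that add atoms: none
Why: Fluoride-mediated desilylation under non-basic conditions avoids enolisation towards the γ-stereocentre C9.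

Step 6
Reactants: 9 bicyclic enone alcohol; 10 but-3-enoic acid
Product: 11 [(1R)-4-oxo-1,2,3,4,5,6-hexahydropentalen-1-yl]methyl but-3-enoate
Conditions: DCC, DMAP (cat.), CH2Cl2, 0 °C
Reagents that add atoms: none
Why: Steglich esterification at low temperature should install the C3–C6 unit on O7 without isomerising the β,γ-unsaturated ester.

Step 7
Reactants: 11 but-3-enoate
Product: 12 [(1R)-4-oxo-1,2,3,4,5,6-hexahydropentalen-1-yl]methyl 2-diazobut-3-enoate
Conditions: p-ABSA, DBU, MeCN, 0 °C
Reagents that add atoms: 4-acetamidobenzenesulfonyl azide, CC(=O)Nc1ccc(cc1)S(=O)(=O)N=[N+]=[N-]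
Why: Regitz-type diazo transfer to the doubly activated α-methylene of a β,γ-unsaturated ester gives the vinyldiazoacetate, while the enone protons are too weakly acidic for DBU.

Step 8
Reactants: 12 enone vinyldiazoacetate
Product: 13 [(1R)-4-(trifluoromethanesulfonyloxy)-1,2,3,6-tetrahydropentalen-1-yl]methyl 2-diazobut-3-enoate
Conditions: LiHMDS, THF, −78 °C; PhNTf2, −78 → −20 °C; cold work-up, used at once
Reagents that add atoms: N-phenylbis(trifluoromethanesulfonimide), O=S(=O)(N(c1ccccc1)S(=O)(=O)C(F)(F)F)C(F)(F)F
Why: Kinetic α′-deprotonation of the enone at C2 and O-triflation give the cross-conjugated dienyl triflate, the one cyclopentadiene isomer with C13=C12–C1=C2 and C14 sp3, which is kept cold to suppress 1,5-hydrogen shifts.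

Step 9
Reactants: 13 dienyl triflate vinyldiazoacetate
Product: 15 tetracyclic lactone vinyl triflate (rings A–D; lactone C6=O/O7/C8H2; C4=C5; C3H2; C12=C1–OTf; C2, C9, C13 as in the target), via divinylcyclopropane 14 (not isolated)
Conditions: Rh2(OAc)4 (1 mol %), CH2Cl2, slow addition of 13, −20 → 20 °C
Reagents that add atoms: none
Why: Rh2(OAc)4 converts the vinyldiazoacetate into a donor/acceptor carbenoid at C5, which adds intramolecularly across the ring-fusion alkene C12=C13 (forming C5–C13 and, transiently, C5–C12) to give cyclopropane 14; because the lactone tether can bridge C5 and C9 on one side only, the C3=C4 vinyl group is forced cis to the ring-A vinyl unit C1=C2, and 14 undergoes a [3,3] shift through a boat transition state that breaks C5–C12 and forms C2–C3. The closest known reaction type is the tandem cyclopropanation/Cope rearrangement (formal [4+3] cycloaddition) of rhodium vinylcarbenoids with cyclopentadienes, including ester-tethered intramolecular cases. Ring C (δ-lactone) closes in the carbene addition as a six-membered ring (homoallylic diazoester mode), and ring B, together with the seven-membered ring C1–C2–C3–C4–C5–C13–C12 of the bicyclo[3.2.1]octadiene, closes in the sigmatropic step. C13 is controlled by C9, since the tether delivers the carbenoid to the diene face that carries the CH2O arm (cis C/D fusion), and C2 is fixed because the bridge must span that same face suprafacially. The step needs cyclopropanation at C12=C13 rather than at the enol triflate alkene C1=C2, C–H insertion or reaction of a hydrogen-shifted diene isomer; the six-membered reach of the tether, the electron-poor character of C1=C2 and the generation and use of 13 below 0 °C should secure this.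

Step 10
Reactants: 15 conjugated lactone vinyl triflate
Product: 16 β,γ-unsaturated lactone vinyl triflate (C3=C4, C5–H)
Conditions: LDA, THF, −78 °C; then AcOH, −78 °C
Reagents that add atoms: none
Why: γ-Deprotonation at C3 and kinetic α-protonation of the lactone dienolate (deconjugation) move the ring-B alkene to C3=C4, and C5 can only be protonated on the face that keeps the lactone cis-fused.

Step 11
Reactants: 16 β,γ-unsaturated lactone vinyl triflate
Product: 17 diol vinyl triflate (C5–CH2OH, C9–CH2OH)
Conditions: DIBAL-H, CH2Cl2, −78 → 0 °C; Rochelle salt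
Reagents that add atoms: none
Why: Hydride reduction of the δ-lactone to the 1,5-diol removes the only base-sensitive carbonyl group, and a vinyl triflate is inert to DIBAL-H.

Step 12
Reactants: 17 diol vinyl triflate
Product: 18 diol enoate (CO2Me on C1, C12=C1)
Conditions: Pd(OAc)2, dppp (cat.), CO (1 atm), MeOH, Et3N, DMF, 60 °C
Reagents that add atoms: carbon monoxide, [C-]#[O+]; methanol, CO
Why: Palladium-catalysed methoxycarbonylation of the vinyl triflate installs the ester carbon on C1, with methanol as solvent outcompeting the free hydroxyls for the acyl-palladium species.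

Step 13
Reactants: 18 diol enoate
Product: 19 diol with C1(CH3)(CO2Me) and C11=C12
Conditions: LDA (3.5 equiv), THF–DMPU, −78 °C; then MeI (1.2 equiv)
Reagents that add atoms: iodomethane, CI
Why: γ-Deprotonation at C11 gives the extended ester enolate, which is alkylated at the α-carbon C1 (deconjugative α-alkylation), and because C12 is trigonal and carries no out-of-plane substituent, MeI should approach the exo face of the bicyclo[3.2.1]octene, anti to the C3=C4–C5 bridge, placing CH3 exo and CO2Me endo as in the target.

Step 14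
Reactants: 19 methylated diol with C11=C12
Product: 20 diol with C12–H (cis-fused rings A/D)
Conditions: Mn(dpm)3 (cat.), PhSiH3, t-BuOOH, i-PrOH, 22 °C
Reagents that add atoms: none
Why: Metal-hydride hydrogen atom transfer hydrogenation adds H• to C11 of the trisubstituted alkene to give the tertiary C12 radical (the 1,2-disubstituted C3=C4 bond should not compete), and the ring-D-constrained radical can accept hydrogen only on the endo face, which gives the cis-fused diquinane.

Step 15
Reactants: 20 saturated diol
Product: 21 dialdehyde (C6HO on C5, C8HO on C9)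
Conditions: DMP, NaHCO3, CH2Cl2, 0 °C
Reagents that add atoms: none
Why: Buffered periodinane oxidation takes both primary alcohols to the aldehyde level without over-oxidation and leaves the hindered methyl ester and the alkene alone.

Step 16
Reactants: 21 dialdehyde; 22 3-methylbutanoyl chloride
Product: 24 target CNP0315847.1, via lactol 23 (not isolated)
Conditions: Et3N, DMAP (cat.), CH2Cl2, 0 °C; then 22, 0 → 20 °C
Reagents that add atoms: none
Why: Base enolises the β,γ-unsaturated C6 aldehyde to the conjugated dienol, whose oxygen closes onto the C8 aldehyde (iridoid-type 1,5-dialdehyde to enol-lactol cyclisation, possible only with C8 and C5 cis), and O-acylation of the equilibrating lactol should take the equatorial anomer with H8 trans to H9, setting C8.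

Compound list
1 | 3-(hydroxymethyl)cyclopent-2-en-1-one | O=C1CCC(CO)=C1 | starting material
2 | 3-{[tri(propan-2-yl)silyl]oxymethyl}cyclopent-2-en-1-one | O=C1CCC(CO[Si](C(C)C)(C(C)C)C(C)C)=C1 | intermediate
3 | diphenyl{[(3R)-3-{[tri(propan-2-yl)silyl]oxymethyl}cyclopent-1-en-1-yl]oxy}silane (not isolated) | O([SiH](c1ccccc1)c1ccccc1)C1=C[C@H](CO[Si](C(C)C)(C(C)C)C(C)C)CC1 | intermediate
4 | lithium (3R)-3-{[tri(propan-2-yl)silyl]oxymethyl}cyclopent-1-en-1-olate (not isolated) | [Li]OC1=C[C@H](CO[Si](C(C)C)(C(C)C)C(C)C)CC1 | intermediate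
5 | (3R)-3-{[tri(propan-2-yl)silyl]oxymethyl}cyclopent-1-en-1-yl trifluoromethanesulfonate | O=S(=O)(OC1=C[C@H](CO[Si](C(C)C)(C(C)C)C(C)C)CC1)C(F)(F)F | intermediate
6 | tributyl(ethenyl)stannane | C=C[Sn](CCCC)(CCCC)CCCC | starting material
7 | 1-[(3R)-3-{[tri(propan-2-yl)silyl]oxymethyl}cyclopent-1-en-1-yl]prop-2-en-1-one | C=CC(=O)C1=C[C@H](CO[Si](C(C)C)(C(C)C)C(C)C)CC1 | intermediate
8 | (4R)-4-{[tri(propan-2-yl)silyl]oxymethyl}-3,4,5,6-tetrahydropentalen-1(2H)-one | O=C1CCC2=C1CC[C@H]2CO[Si](C(C)C)(C(C)C)C(C)C | intermediate
9 | (4R)-4-(hydroxymethyl)-3,4,5,6-tetrahydropentalen-1(2H)-one | O=C1CCC2=C1CC[C@H]2CO | intermediate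
10 | but-3-enoic acid | C=CCC(=O)O | starting material
11 | [(1R)-4-oxo-1,2,3,4,5,6-hexahydropentalen-1-yl]methyl but-3-enoate | O=C1CCC2=C1CC[C@H]2COC(=O)CC=C | intermediate
12 | [(1R)-4-oxo-1,2,3,4,5,6-hexahydropentalen-1-yl]methyl 2-diazobut-3-enoate | O=C1CCC2=C1CC[C@H]2COC(=O)C(=[N+]=[N-])C=C | intermediate
13 | [(1R)-4-(trifluoromethanesulfonyloxy)-1,2,3,6-tetrahydropentalen-1-yl]methyl 2-diazobut-3-enoate | C=CC(=[N+]=[N-])C(=O)OC[C@@H]1CCC2=C1CC=C2OS(=O)(=O)C(F)(F)F | intermediate
14 | cis-divinylcyclopropane (cyclopropane C5/C12/C13 fused to the δ-lactone and to rings A and D; vinyl C3=C4 on C5 cis to C1(OTf)=C2; not isolated) | C=C[C@]12C(=O)OC[C@@H]3CC[C@@]1(C(OS(=O)(=O)C(F)(F)F)=CC4)[C@]234 | intermediate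
15 | tetracyclic conjugated lactone vinyl triflate (C6=O, C4=C5, C3H2, C12=C1–OTf) | O=S(=O)(OC=1[C@@H]2CC=C3C(=O)OC[C@@H]4CCC=1[C@]34C2)C(F)(F)F | intermediate
16 | tetracyclic β,γ-unsaturated lactone vinyl triflate (C3=C4, C5–H) | O=S(=O)(OC=1[C@@H]2C=C[C@@H]3C(=O)OC[C@@H]4CCC=1[C@]34C2)C(F)(F)F | intermediate
17 | tricyclic diol vinyl triflate (C5–CH2OH, C9–CH2OH, C3=C4, C12=C1–OTf) | OC[C@@H]1CCC2=C(OS(=O)(=O)C(F)(F)F)[C@H]3C[C@@]12[C@@H](CO)C=C3 | intermediate
18 | tricyclic diol enoate (methyl ester on C1, C12=C1) | OC[C@@H]1CCC2=C(C(=O)OC)[C@H]3C[C@@]12[C@@H](CO)C=C3 | intermediate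
19 | tricyclic diol with C1(CH3)(CO2Me) and C11=C12 | OC[C@@H]1CC=C2[C@](C)(C(=O)OC)[C@H]3C[C@@]12[C@@H](CO)C=C3 | intermediate
20 | tricyclic diol with C12–H (rings A/D cis-fused) | OC[C@@H]1CC[C@H]2[C@](C)(C(=O)OC)[C@H]3C[C@@]12[C@@H](CO)C=C3 | intermediate
21 | tricyclic dialdehyde (C6HO on C5, C8HO on C9) | O=C[C@@H]1CC[C@H]2[C@](C)(C(=O)OC)[C@H]3C[C@@]12[C@@H](C=O)C=C3 | intermediate
22 | 3-methylbutanoyl chloride | CC(C)CC(=O)Cl | starting material
23 | lactol (ring C closed, C8–OH; not isolated in step 16) | COC(=O)[C@]1(C)[C@@H]2C=CC3=CO[C@@H](O)[C@@H]4CC[C@@H]1[C@]34C2 | intermediate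
24 | CNP0315847.1, (1R,2S,8S,9R,12R,13S) in the locants above | COC(=O)[C@]1(C)[C@@H]2C=CC3=CO[C@@H](OC(=O)CC(C)C)[C@@H]4CC[C@@H]1[C@]34C2 | target

Total step count: 16. Longest linear sequence: 16 steps (1 → 24).

Steps most likely to fail

Step 9 (key step). The carbenoid may fail to engage the tetrasubstituted, triflate-deactivated C12=C13 bond, so that carbene dimerisation, C–H insertion or a 1,5-hydrogen shift of the diene takes over. The fallback changes the diene partner and sets out from 12. Soft enolisation (TBSOTf, Et3N, CH2Cl2, −78 °C, no strong base) gives the more nucleophilic 2-silyloxydiene, tert-butyldimethylsilyl dienol ether F1. Treatment with Rh2(OAc)4 in the same flask should give silyl enol ether lactone F2 by the same cyclopropanation/Cope sequence or its stepwise zwitterionic variant. CsF and PhNTf2 in DME then convert F2 into vinyl triflate 15, where the route is rejoined.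

Step 13. Methylation of the trianion of 18 may stall, go to oxygen, or lose facial selectivity through aggregation of the alkoxide-bearing dienolate. The fallback sets out from 18 and masks both hydroxyls first. TBSCl and imidazole give bis-silyl ether F3; KHMDS then MeI (THF, −78 °C) act on the single ester dienolate to give methylated bis-silyl ether F4; TBAF returns diol 19.

Step 16. Acylation may intercept the open dienol, giving an acyclic dienyl ester, or may attach the acyl group to the wrong face of C8.

Further compounds
F1 | step 9 | [(1R)-4-{[tert-butyl(dimethyl)silyl]oxy}-1,2,3,6-tetrahydropentalen-1-yl]methyl 2-diazobut-3-enoate | C=CC(=[N+]=[N-])C(=O)OC[C@@H]1CCC2=C1CC=C2O[Si](C)(C)C(C)(C)C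
F2 | step 9 | tetracyclic conjugated lactone tert-butyldimethylsilyl enol ether (as 15 with OTBS on C1) | CC(C)(C)[Si](C)(C)OC=1[C@@H]2CC=C3C(=O)OC[C@@H]4CCC=1[C@]34C2
F3 | step 13 | bis(tert-butyldimethylsilyl) ether of 18 | CC(C)(C)[Si](C)(C)OC[C@@H]1CCC2=C(C(=O)OC)[C@H]3C[C@@]12[C@@H](CO[Si](C)(C)C(C)(C)C)C=C3
F4 | step 13 | bis(tert-butyldimethylsilyl) ether of 19 | CC(C)(C)[Si](C)(C)OC[C@@H]1CC=C2[C@](C)(C(=O)OC)[C@H]3C[C@@]12[C@@H](CO[Si](C)(C)C(C)(C)C)C=C3
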